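The numbers of this flask stand for no real mixture; the rest is arithmetic.

I chose to watch intermediate B, not the starting material, on a repeat of these flasks.

common to all: starting material 0.051 M; partner 3.00 equiv; time 1.5 min

| flask | remark | temperature |
|---|---|---|
| Sunday's | at 90 °C until 1.0 min, from then on at 150 °C |  |
| Saturday's |  | 90 °C |
| Monday's |  | 120 °C |
| Thursday's |  | 150 °C |

    intermediate B → target (k1 = 0.00102 s⁻¹, Ea1 = 107 kJ mol⁻¹)
    target → over-reaction product (k2 = 1.60 × 10⁻⁵ s⁻¹, Ea2 = 125 kJ mol⁻¹)
    partner + intermediate A → intermediate B (k3 = 0.0351 L mol⁻¹ s⁻¹, Ea3 = 57.0 kJ mol⁻¹)
    starting material ⇌ intermediate A (K4 = 0.51, k4 = 0.122 s⁻¹, Ea4 = 105 kJ mol⁻¹, ΔH4 = −9.00 kJ mol⁻¹)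
    (constants at 90 °C)

- the constants hold at 90 °C; other temperatures follow from the activation energies and enthalpies

- the flask that comes out highest in amount of target, in percent of the starting material charged, or "all alike" when all lie within 1.5 percentage points (Sunday's / Saturday's / Monday's / Thursday's / all alike)
- target at the end, in percent of the starting material charged, Sunday's
- target at the end, in percent of the starting material charged, Saturday's
- target at the end, in percent of the starting material charged, Monday's
- target at the end, in percent of the starting material charged, Thursday's

My reckoning went by step one, which turns intermediate B into target. Its constant scales from 0.00102 s⁻¹ at 90 °C to 0.155 s⁻¹ at 150 °C, so the lifetime of intermediate B at 150 °C, the time in which step one lowers c(intermediate B) by a factor e, was 6.44 s. Time divided by lifetime counts the lifetimes a flask gets.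

Thursday's got 14.0, and Sunday's got 4.66 in its hot stretch. Monday's got 1.37 and Saturday's 0.0918. So I ranked them Thursday's, Sunday's, Monday's, Saturday's, because the counts fell in that order. The danger was step two, but Thursday's gave target itself 0.510 lifetimes, far fewer than intermediate B had. I took that as a loss and not a reversal of the order. My count stopped at this ranking and gave no yields.

The forecast did give yields: 55.7% for Thursday's, 36.9% for Sunday's, 20.6% for Monday's and 0.64% for Saturday's, with Thursday's highest. It treated the feed into intermediate B as pseudo-first-order, “slowed by partner use”.

The simulation put Thursday's highest at 55.7%, with Sunday's at 36.7%, Monday's at 20.5% and Saturday's at 0.633%. The same flask as Thursday's with 0.750 equiv of partner ended at 21.3%, lower than Thursday's itself. Thursday's own 14.0 lifetimes ended with c(intermediate B) at 2.41%. In Sunday's, c(intermediate B) stood at 9.34% at the change, and by my count 4.66 lifetimes cut that stock to 0.0884%, while the flask ended with 6.52%.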